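**Strategy**

Everything rests on cutting the oxepine at C3–CH2 and the pyranone at O1–C2, which unravels the target to an acyclic diaryl ynone whose ring B oxygen at C2' already carries the enantiopure CH(CMe2OH)CH2I arm, derived from prenol epoxide. In one operation pyrrolidine adds to the alkyne carbon on ring B (future C2) and the enaminone carbon thus created (future C3) displaces iodide, so the seven-membered ring is forged before any pyranone exists. The step exploits that C3, the oxepine carbon bonded to CH2, is alpha to the C4 carbonyl, and that ring A has a mirror plane through C4a and C7, so either masked ortho oxygen can close the pyranone in the final acid step.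

Key step: step 13

Remark: locants follow flavone numbering (O1, C2, C3, C4, ring A C5 to C8, ring B primed); ArA stands for 2,4,6-tris(methoxymethoxy)-3,5-bis(3-methylbut-2-enyl)phenyl; the carbinol epimers of 13 and 14 and the alkene geometry of 18 are left undefined because both elements vanish in later steps.

**Route**

Step 1
Reactants: 1 prenol (3-methylbut-2-en-1-ol)
Product: 2 (S)-3,3-dimethylglycidol [(2S)-3,3-dimethyloxiran-2-yl]methanol
Conditions: Ti(OiPr)4 (5 mol%), L-(+)-diisopropyl tartrate (6 mol%), t-BuOOH (anhydrous), 4 Å MS, CH2Cl2, −20 °C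
Reagents that add atoms: tert-butyl hydroperoxide, CC(C)(C)OO
Why: Sharpless asymmetric epoxidation of a primary allylic alcohol, in which the L-(+)-tartrate titanium catalyst delivers the peroxide oxygen to the alkene face that makes C2 (S), as it does for other 3-substituted allylic alcohols, and thereby sets the only stereocentre of the route.

Step 2
Reactants: 2 (S)-3,3-dimethylglycidol
Product: 3 tert-butyl{[(2S)-3,3-dimethyloxiran-2-yl]methoxy}diphenylsilane
Conditions: TBDPSCl, imidazole, CH2Cl2, 0 °C to rt
Reagents that add atoms: tert-butyl(chloro)diphenylsilane (TBDPSCl), CC(C)(C)[Si](Cl)(c1ccccc1)c1ccccc1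
Why: Imidazole-promoted silylation of a primary alcohol under neutral conditions that neither open the epoxide nor trigger a Payne rearrangement, giving a bulky silyl ether that resists migration later.

Step 3
Reactants: 4 2,4-dihydroxybenzaldehyde
Product: 5 2-hydroxy-4-(methoxymethoxy)benzaldehyde
Conditions: MOMCl (1.05 equiv), K2CO3, acetone, 0 °C to rt
Reagents that add atoms: chloromethyl methyl ether (MOMCl), COCCl
Why: Williamson-type O-alkylation that is selective because the 2-hydroxyl is held in a hydrogen bond to the formyl group and reacts far more slowly than the free 4-hydroxyl.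

Step 4
Reactants: 3 tert-butyl{[(2S)-3,3-dimethyloxiran-2-yl]methoxy}diphenylsilane, 5 2-hydroxy-4-(methoxymethoxy)benzaldehyde
Product: 6 2-{[(2R)-1-(tert-butyldiphenylsilyloxy)-3-hydroxy-3-methylbutan-2-yl]oxy}-4-(methoxymethoxy)benzaldehyde
Conditions: Cs2CO3 (0.3 equiv), DMF, 90 °C
Reagents that add atoms: none
Why: Base-mediated SN2 opening of an epoxide by a phenoxide, which can only attack the secondary carbon C2 because the other terminus is fully substituted, so the tertiary alcohol is released and C2 is inverted cleanly from the (S)-epoxide to the (R)-aryl ether of the target, while the substoichiometric base keeps the tertiary alkoxide protonated and so suppresses silyl or aryl migration.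

Step 5
Reactants: 6 2-{[(2R)-1-(tert-butyldiphenylsilyloxy)-3-hydroxy-3-methylbutan-2-yl]oxy}-4-(methoxymethoxy)benzaldehyde
Product: 7 (3R)-4-(tert-butyldiphenylsilyloxy)-3-[2-ethynyl-5-(methoxymethoxy)phenoxy]-2-methylbutan-2-ol
Conditions: dimethyl (1-diazo-2-oxopropyl)phosphonate, K2CO3, MeOH, 0 °C to rt
Reagents that add atoms: dimethyl (1-diazo-2-oxopropyl)phosphonate (Ohira-Bestmann reagent), CC(=O)C(=[N+]=[N-])P(=O)(OC)OC
Why: Ohira-Bestmann modification of the Seyferth-Gilbert homologation, whose carbonate/methanol conditions leave the silyl ether, the MOM acetal and the tertiary alcohol alone and cannot epimerise the stereocentre, which is not alpha to the carbonyl.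

Step 6
Reactants: 8 2,4,6-trihydroxybenzaldehyde, 9 prenyl bromide (1-bromo-3-methylbut-2-ene)
Product: 10 2,4,6-trihydroxy-3,5-bis(3-methylbut-2-enyl)benzaldehyde
Conditions: 9 (2.2 equiv), 10% aq. KOH, 0 °C to rt
Reagents that add atoms: none
Why: Double C-alkylation of an acylphloroglucinol phenoxide in water, where hydrogen bonding to the oxygens steers the allylic bromide to the two equivalent nucleophilic ring carbons C3 and C5, a known if modest entry to 3,5-diprenyl acylphloroglucinols.

Step 7
Reactants: 10 2,4,6-trihydroxy-3,5-bis(3-methylbut-2-enyl)benzaldehyde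
Product: 11 2,4,6-tris(methoxymethoxy)-3,5-bis(3-methylbut-2-enyl)benzaldehyde
Conditions: NaH, MOMCl, DMF, 0 °C to rt
Reagents that add atoms: chloromethyl methyl ether (MOMCl), COCCl
Why: Williamson etherification of the triphenoxide with a hard electrophile gives O-alkylation at all three oxygens, the two chelated ones included, so that neither ortho oxygen can cyclise before the key step.

Step 8
Reactants: 7 (3R)-4-(tert-butyldiphenylsilyloxy)-3-[2-ethynyl-5-(methoxymethoxy)phenoxy]-2-methylbutan-2-ol, 11 2,4,6-tris(methoxymethoxy)-3,5-bis(3-methylbut-2-enyl)benzaldehyde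
Product: 13 1-ArA-3-{2-[(2R)-1-(tert-butyldiphenylsilyloxy)-3-hydroxy-3-methylbutan-2-yl]oxy-4-(methoxymethoxy)phenyl}prop-2-yn-1-ol (both C1 epimers), via dilithium acetylide alkoxide 12 (not isolated)
Conditions: 7, n-BuLi (2.05 equiv), THF, −78 °C; then 11, −78 to −20 °C; aq. NH4Cl
Reagents that add atoms: none
Why: 1,2-Addition of a lithium acetylide to an aromatic aldehyde, with the second equivalent of base held on the tertiary alcohol, in which the new carbinol centre forms without control and is erased by the oxidation of step 10.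

Step 9
Reactants: 13 silyl-protected propargylic alcohol
Product: 14 (2R)-2-{2-[3-ArA-3-hydroxyprop-1-ynyl]-5-(methoxymethoxy)phenoxy}-3-methylbutane-1,3-diol (both carbinol epimers)
Conditions: TBAF, AcOH, THF, rt
Reagents that add atoms: none
Why: Buffered fluoride cleavage of the silyl ether, done while the alkyne is still a propargylic alcohol so that neither fluoride nor an alkoxide ever meets a Michael-accepting ynone.

Step 10
Reactants: 14 propargylic triol
Product: 15 1-ArA-3-{2-[(2R)-1,3-dihydroxy-3-methylbutan-2-yl]oxy-4-(methoxymethoxy)phenyl}prop-2-yn-1-one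
Conditions: activated MnO2 (excess), CH2Cl2, rt
Reagents that add atoms: none
Why: MnO2 oxidation is selective for the benzylic-propargylic secondary alcohol, leaves the primary and tertiary aliphatic alcohols and the prenyl groups untouched, and removes the uncontrolled carbinol centre.

Step 11
Reactants: 15 hydroxy ynone
Product: 16 (2R)-2-[2-(3-ArA-3-oxoprop-1-ynyl)-5-(methoxymethoxy)phenoxy]-3-hydroxy-3-methylbutyl methanesulfonate
Conditions: MsCl (1.1 equiv), Et3N, CH2Cl2, −20 °C
Reagents that add atoms: methanesulfonyl chloride, CS(=O)(=O)Cl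
Why: Sulfonylation through sulfene is fast for the primary alcohol at low temperature, the tertiary alcohol does not compete, and the brief cold exposure to Et3N gives the neutral alcohol no time for conjugate addition to the ynone.

Step 12
Reactants: 16 ynone mesylate
Product: 17 1-ArA-3-{2-[(2S)-3-hydroxy-1-iodo-3-methylbutan-2-yl]oxy-4-(methoxymethoxy)phenyl}prop-2-yn-1-one
Conditions: NaI, NaHCO3, 2-butanone, 65 °C, dark
Reagents that add atoms: sodium iodide, [Na+].[I-]
Why: Finkelstein exchange at a primary carbon in a buffered aprotic medium where iodide cannot add productively to the ynone; the descriptor of the stereocentre becomes (S) only through the priority rules, since no bond to it changes.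

Step 13
Reactants: 17 iodo ynone
Product: 20 [(2R)-2-(2-hydroxypropan-2-yl)-8-(methoxymethoxy)-5-(pyrrolidin-1-yl)-2,3-dihydro-1-benzoxepin-4-yl](ArA)methanone, via acyclic pyrrolidinyl enaminone 18 (not isolated), via cyclic iminium iodide 19 (not isolated)
Conditions: pyrrolidine (1.05 equiv), MeCN, 0 °C to rt; then i-Pr2NEt (2 equiv), 70 °C
Reagents that add atoms: pyrrolidine, C1CCNC1
Why: Proposed new method: pyrrolidine adds in conjugate fashion to the alkyne carbon bound to ring B (future C2) to give the push-pull enaminone 18, whose alpha carbon (future C3) then displaces the primary iodide intramolecularly to give iminium iodide 19, and i-Pr2NEt removes the alpha proton to restore the conjugated enaminone 20. The closest known reaction types are the amine addition to aryl ynones that precedes flavone formation and the intramolecular C-alkylation of vinylogous amides by tethered alkyl halides, but their union on an ynone that carries its own electrophile has not been shown. Only the oxepine ring closes, in a 7-exo-tet mode, and the pyranone stays open because all three oxygens of ring A are MOM ethers. No lasting stereocentre is created, since the transient sp3 alpha carbon of 19 is flattened on deprotonation, and the existing centre is a spectator whose descriptor returns to (R) merely because iodine is lost. The step needs C-alkylation to beat N- and O-alkylation, E2 loss of HI and intermolecular amination: the ynone consumes the single equivalent of pyrrolidine at low temperature before any heating, the enaminone nitrogen is tertiary and delocalised, O-alkylation would demand a nine-membered ring, and the twisted ring B holds its O-CH-CH2I arm over the pi face of the alpha carbon.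

Step 14
Reactants: 20 cyclic enaminone
Product: 22 target CNP0328977.2: (R)-5,7,4'-trihydroxy-6,8-diprenylflavone bridged from C3 through CH2-CH(CMe2OH) to the 2'-oxygen, via tetraphenol enaminone 21 (not isolated)
Conditions: 3 M aq. HCl, MeOH, 50 °C
Reagents that add atoms: none
Why: Acid cleaves the four MOM acetals, and a freed ortho phenol of ring A then adds to the protonated enaminone carbon C2 and expels pyrrolidine (the standard enaminone-to-chromone cyclocondensation, 6-exo-trig on the iminium), the two ortho hydroxyls being equivalent so that a single flavone results with the stereocentre untouched.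

**Compound list**

1 | prenol (3-methylbut-2-en-1-ol) | CC(C)=CCO | starting material
2 | (S)-3,3-dimethylglycidol [(2S)-3,3-dimethyloxiran-2-yl]methanol | OC[C@@H]1OC1(C)C | intermediate
3 | tert-butyl{[(2S)-3,3-dimethyloxiran-2-yl]methoxy}diphenylsilane | CC(C)(C)[Si](c1ccccc1)(c1ccccc1)OC[C@@H]1OC1(C)C | intermediate
4 | 2,4-dihydroxybenzaldehyde | O=Cc1ccc(O)cc1O | starting material
5 | 2-hydroxy-4-(methoxymethoxy)benzaldehyde | COCOc1ccc(C=O)c(O)c1 | intermediate
6 | 2-{[(2R)-1-(tert-butyldiphenylsilyloxy)-3-hydroxy-3-methylbutan-2-yl]oxy}-4-(methoxymethoxy)benzaldehyde | CC(C)(C)[Si](c1ccccc1)(c1ccccc1)OC[C@H](C(C)(C)O)Oc1cc(OCOC)ccc1C=O | intermediate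
7 | (3R)-4-(tert-butyldiphenylsilyloxy)-3-[2-ethynyl-5-(methoxymethoxy)phenoxy]-2-methylbutan-2-ol | CC(C)(C)[Si](c1ccccc1)(c1ccccc1)OC[C@H](C(C)(C)O)Oc1cc(OCOC)ccc1C#C | intermediate
8 | 2,4,6-trihydroxybenzaldehyde | O=Cc1c(O)cc(O)cc1O | starting material
9 | prenyl bromide (1-bromo-3-methylbut-2-ene) | CC(C)=CCBr | starting material
10 | 2,4,6-trihydroxy-3,5-bis(3-methylbut-2-enyl)benzaldehyde | O=Cc1c(O)c(CC=C(C)C)c(O)c(CC=C(C)C)c1O | intermediate
11 | 2,4,6-tris(methoxymethoxy)-3,5-bis(3-methylbut-2-enyl)benzaldehyde | COCOc1c(CC=C(C)C)c(OCOC)c(CC=C(C)C)c(OCOC)c1C=O | intermediate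
12 | dilithium salt of 7 (lithium acetylide and lithium tertiary alkoxide; not isolated) | CC(C)(C)[Si](c1ccccc1)(c1ccccc1)OC[C@H](C(C)(C)O[Li])Oc1cc(OCOC)ccc1C#C[Li] | intermediate
13 | 1-ArA-3-{2-[(2R)-1-(tert-butyldiphenylsilyloxy)-3-hydroxy-3-methylbutan-2-yl]oxy-4-(methoxymethoxy)phenyl}prop-2-yn-1-ol (both C1 epimers) | CC(C)(C)[Si](c1ccccc1)(c1ccccc1)OC[C@H](C(C)(C)O)Oc1cc(OCOC)ccc1C#CC(O)c1c(OCOC)c(CC=C(C)C)c(OCOC)c(CC=C(C)C)c1OCOC | intermediate
14 | (2R)-2-{2-[3-ArA-3-hydroxyprop-1-ynyl]-5-(methoxymethoxy)phenoxy}-3-methylbutane-1,3-diol (both carbinol epimers) | OC[C@H](C(C)(C)O)Oc1cc(OCOC)ccc1C#CC(O)c1c(OCOC)c(CC=C(C)C)c(OCOC)c(CC=C(C)C)c1OCOC | intermediate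
15 | 1-ArA-3-{2-[(2R)-1,3-dihydroxy-3-methylbutan-2-yl]oxy-4-(methoxymethoxy)phenyl}prop-2-yn-1-one | OC[C@H](C(C)(C)O)Oc1cc(OCOC)ccc1C#CC(=O)c1c(OCOC)c(CC=C(C)C)c(OCOC)c(CC=C(C)C)c1OCOC | intermediate
16 | (2R)-2-[2-(3-ArA-3-oxoprop-1-ynyl)-5-(methoxymethoxy)phenoxy]-3-hydroxy-3-methylbutyl methanesulfonate | CS(=O)(=O)OC[C@H](C(C)(C)O)Oc1cc(OCOC)ccc1C#CC(=O)c1c(OCOC)c(CC=C(C)C)c(OCOC)c(CC=C(C)C)c1OCOC | intermediate
17 | 1-ArA-3-{2-[(2S)-3-hydroxy-1-iodo-3-methylbutan-2-yl]oxy-4-(methoxymethoxy)phenyl}prop-2-yn-1-one | IC[C@H](C(C)(C)O)Oc1cc(OCOC)ccc1C#CC(=O)c1c(OCOC)c(CC=C(C)C)c(OCOC)c(CC=C(C)C)c1OCOC | intermediate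
18 | 1-ArA-3-{2-[(2S)-3-hydroxy-1-iodo-3-methylbutan-2-yl]oxy-4-(methoxymethoxy)phenyl}-3-(pyrrolidin-1-yl)prop-2-en-1-one (alkene geometry undefined; not isolated) | IC[C@H](C(C)(C)O)Oc1cc(OCOC)ccc1C(N1CCCC1)=CC(=O)c1c(OCOC)c(CC=C(C)C)c(OCOC)c(CC=C(C)C)c1OCOC | intermediate
19 | 1-[(2R)-4-(ArA-carbonyl)-2-(2-hydroxypropan-2-yl)-8-(methoxymethoxy)-3,4-dihydro-2H-1-benzoxepin-5-ylidene]pyrrolidinium iodide (C4 epimers; not isolated) | O=C(c1c(OCOC)c(CC=C(C)C)c(OCOC)c(CC=C(C)C)c1OCOC)C1C[C@H](C(C)(C)O)Oc2cc(OCOC)ccc2C1=[N+]1CCCC1.[I-] | intermediate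
20 | [(2R)-2-(2-hydroxypropan-2-yl)-8-(methoxymethoxy)-5-(pyrrolidin-1-yl)-2,3-dihydro-1-benzoxepin-4-yl](ArA)methanone | O=C(c1c(OCOC)c(CC=C(C)C)c(OCOC)c(CC=C(C)C)c1OCOC)C1=C(N2CCCC2)c2ccc(OCOC)cc2O[C@@H](C(C)(C)O)C1 | intermediate
21 | [(2R)-8-hydroxy-2-(2-hydroxypropan-2-yl)-5-(pyrrolidin-1-yl)-2,3-dihydro-1-benzoxepin-4-yl][2,4,6-trihydroxy-3,5-bis(3-methylbut-2-enyl)phenyl]methanone (not isolated) | O=C(c1c(O)c(CC=C(C)C)c(O)c(CC=C(C)C)c1O)C1=C(N2CCCC2)c2ccc(O)cc2O[C@@H](C(C)(C)O)C1 | intermediate
22 | CNP0328977.2: (R)-5,7,4'-trihydroxy-6,8-diprenylflavone bridged from C3 through CH2-CH(CMe2OH) to the 2'-oxygen | CC(C)=CCc1c(O)c(CC=C(C)C)c2oc3c(c(=O)c2c1O)C[C@H](C(C)(C)O)Oc1cc(O)ccc1-3 | target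

**Step count**

Total steps: 14. Longest linear sequence: 11 steps (1, 2, 4, 5, 8, 9, 10, 11, 12, 13, 14, from prenol 1 to target 22).

**Steps most likely to fail**

Step 13. The neutral enaminone carbon may be too weak a nucleophile for a beta-branched, beta-oxygenated primary iodide, so that the seven-membered closure is outrun by E2 loss of HI or by thermal breakdown of the enaminone. The fallback replaces the neutral nucleophile by an enolate and uses only known reactions. It sets out from 17: pyrrolidine addition followed at once by aqueous oxalic acid in THF would hydrolyse enaminone 18 to 1-ArA-3-{2-[(2S)-3-hydroxy-1-iodo-3-methylbutan-2-yl]oxy-4-(methoxymethoxy)phenyl}propane-1,3-dione F1. Cs2CO3 in DMF at room temperature should then alkylate the doubly activated carbon intramolecularly, an ordinary 1,3-dicarbonyl C-alkylation, to give (2R)-4-(ArA-carbonyl)-2-(2-hydroxypropan-2-yl)-8-(methoxymethoxy)-3,4-dihydro-1-benzoxepin-5(2H)-one F2. Treatment with 3 M HCl in MeOH at 50 °C would remove the MOM groups and cyclodehydrate the ortho-hydroxyaryl 1,3-diketone in the classical flavone manner, which comes back to the route at 22.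

Step 4. The formyl-stabilised phenoxide is a weak nucleophile and the epoxide carbon it must attack is flanked by a fully substituted carbon and a bulky silyloxymethyl group, so the opening may stall while prolonged heating degrades the aldehyde and erodes regioselectivity. The fallback raises the leaving-group ability instead of the temperature and sets out from 3. Acid-catalysed hydrolysis (cat. HClO4, THF/H2O, 0 °C), in which water enters at the tertiary carbon and the C2–O bond keeps its configuration, would give (2S)-1-(tert-butyldiphenylsilyloxy)-3-methylbutane-2,3-diol F3. SOCl2 and Et3N would convert it into the cyclic sulfite (5S)-5-[(tert-butyldiphenylsilyloxy)methyl]-4,4-dimethyl-1,3,2-dioxathiolane 2-oxide F4, and RuCl3 (cat.) with NaIO4 would oxidise this to the cyclic sulfate, the corresponding 2,2-dioxide F5. The potassium phenoxide of 5 (K2CO3, DMF, rt) should open the sulfate at the secondary carbon with inversion to potassium (3R)-4-(tert-butyldiphenylsilyloxy)-3-[2-formyl-5-(methoxymethoxy)phenoxy]-2-methylbutan-2-yl sulfate F6. Catalytic H2SO4 with one equivalent of water in THF would cleave the tertiary sulfate monoester and return to the route at 6.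

Step 6. The alkylation of an ambident triphenoxide may stop at the mono-prenyl stage or run on to geminal diprenyl dienones and O-prenyl ethers, leaving little of the 3,5-diprenyl compound. The fallback builds the pattern by directed ortho-metalation and sets out from 9 together with purchased phloroglucinol. NaH and MOMCl would give 1,3,5-tris(methoxymethoxy)benzene F7. Lithiation (n-BuLi, THF, 0 °C) between two MOM ethers, followed by CuI (cat.) and 9, would give 1,3,5-tris(methoxymethoxy)-2-(3-methylbut-2-enyl)benzene F8, and a second identical cycle would give 1,3,5-tris(methoxymethoxy)-2,4-bis(3-methylbut-2-enyl)benzene F9. A third lithiation at the last ring position, quenched with DMF, would deliver the aldehyde and rejoin the route at 11.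

**Further compounds**

F1 | step 13 | 1-ArA-3-{2-[(2S)-3-hydroxy-1-iodo-3-methylbutan-2-yl]oxy-4-(methoxymethoxy)phenyl}propane-1,3-dione | IC[C@H](C(C)(C)O)Oc1cc(OCOC)ccc1C(=O)CC(=O)c1c(OCOC)c(CC=C(C)C)c(OCOC)c(CC=C(C)C)c1OCOC
F2 | step 13 | (2R)-4-(ArA-carbonyl)-2-(2-hydroxypropan-2-yl)-8-(methoxymethoxy)-3,4-dihydro-1-benzoxepin-5(2H)-one (C4 epimers) | O=C(c1c(OCOC)c(CC=C(C)C)c(OCOC)c(CC=C(C)C)c1OCOC)C1C[C@H](C(C)(C)O)Oc2cc(OCOC)ccc2C1=O
F3 | step 4 | (2S)-1-(tert-butyldiphenylsilyloxy)-3-methylbutane-2,3-diol | CC(C)(C)[Si](c1ccccc1)(c1ccccc1)OC[C@@H](C(C)(C)O)O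
F4 | step 4 | (5S)-5-[(tert-butyldiphenylsilyloxy)methyl]-4,4-dimethyl-1,3,2-dioxathiolane 2-oxide (sulfur epimers) | CC(C)(C)[Si](c1ccccc1)(c1ccccc1)OC[C@@H]1OS(=O)OC1(C)C
F5 | step 4 | (5S)-5-[(tert-butyldiphenylsilyloxy)methyl]-4,4-dimethyl-1,3,2-dioxathiolane 2,2-dioxide | CC(C)(C)[Si](c1ccccc1)(c1ccccc1)OC[C@@H]1OS(=O)(=O)OC1(C)C
F6 | step 4 | potassium (3R)-4-(tert-butyldiphenylsilyloxy)-3-[2-formyl-5-(methoxymethoxy)phenoxy]-2-methylbutan-2-yl sulfate | CC(C)(C)[Si](c1ccccc1)(c1ccccc1)OC[C@H](C(C)(C)OS(=O)(=O)[O-])Oc1cc(OCOC)ccc1C=O.[K+]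
F7 | step 6 | 1,3,5-tris(methoxymethoxy)benzene | COCOc1cc(OCOC)cc(OCOC)c1
F8 | step 6 | 1,3,5-tris(methoxymethoxy)-2-(3-methylbut-2-enyl)benzene | COCOc1cc(OCOC)c(CC=C(C)C)c(OCOC)c1
F9 | step 6 | 1,3,5-tris(methoxymethoxy)-2,4-bis(3-methylbut-2-enyl)benzene | COCOc1cc(OCOC)c(CC=C(C)C)c(OCOC)c1CC=C(C)C
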